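**Retrosynthetic overview**
- The ester is cut back to the free 3,4-diol (azulene numbering), and the diol to a bicyclic β-hydroxy enone by hydroxyl-directed 1,2-reduction.
- The β-hydroxy enone is opened in one [3+2] operation: the homoenolate of ethyl isopropyl ketone (from 1-isopropylcyclopropanol) is joined through its β-carbon to a β-carbon of an achiral cross-conjugated cycloheptadienone, and the enolate formed closes the cyclopentane by aldol addition.
- The dienone comes from double β-elimination of an oxygen bridge, after hydrogenation of the [4+3] adduct of 2,5-dimethylfuran and an oxyallyl cation; the cyclopropanol comes from a Kulinkovich reaction.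
- Ring order: seven-membered ring first ([4+3]), five-membered ring second ([3+2]), ester last.

Assumption: azulene numbering is used (C3 = carbinol carbon bearing isopropyl, C3a/C8a = ring-fusion carbons, C4 = ester carbon); 1,1,3,3-tetrabromoacetone and the chiral NHC precursor L* (2-[trans-3-mesityl-4,5-diphenylimidazolinium-1-yl]benzenesulfonate, as either single enantiomer) are taken as purchasable.

**Step 1**
Reactants: 1 2,5-dimethylfuran; 2 1,1,3,3-tetrabromopropan-2-one
Product: 4 1,5-dimethyl-8-oxabicyclo[3.2.1]oct-6-en-3-one (meso), via dibromo cycloadduct 3 (not isolated)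
Conditions: Zn dust, B(OEt)3, THF, 0 °C → rt; then Zn/Cu couple, NH4Cl, MeOH, rt
Reagents that add atoms: none
Why: Zinc reduces 2 to a zinc enolate that ionises to the 1,3-dibromo-oxyallyl cation, which undergoes [4+3] cycloaddition across the furan diene, and zinc/copper then removes both α-bromines reductively; the product is an achiral meso ketone, so no stereochemistry is at stake.

**Step 2**
Reactants: 4 1,5-dimethyl-8-oxabicyclo[3.2.1]oct-6-en-3-one
Product: 5 1,5-dimethyl-8-oxabicyclo[3.2.1]octan-3-one (meso)
Conditions: H2 (1 atm), Pd/C (10 wt%), EtOAc, rt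
Reagents that add atoms: none
Why: Catalytic hydrogenation of the strained cis-disubstituted alkene is fast and leaves the ketone and the ether bridge untouched.

**Step 3**
Reactants: 5 1,5-dimethyl-8-oxabicyclo[3.2.1]octan-3-one
Product: 7 3,6-dimethylcyclohepta-2,6-dien-1-one, via hydroxy enone 6 (not isolated)
Conditions: TsOH·H2O (0.1 equiv), toluene, reflux, Dean–Stark
Reagents that add atoms: none
Why: Acid-catalysed enolisation triggers β-elimination of the tertiary bridging ether (retro-oxa-Michael) to 6, whose tertiary β-hydroxyl is then lost by dehydration toward the carbonyl, giving the achiral, mirror-symmetric cross-conjugated dienone.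

**Step 4**
Reactants: 8 methyl 2-methylpropanoate
Product: 9 1-(propan-2-yl)cyclopropan-1-ol
Conditions: EtMgBr (2.4 equiv), Ti(OiPr)4 (0.2 equiv), Et2O, 0 °C → rt; then H2O
Reagents that add atoms: ethylmagnesium bromide, CC[Mg]Br
Why: Kulinkovich cyclopropanation, in which the titanacyclopropane formed from EtMgBr and Ti(OiPr)4 acts as a 1,2-dicarbanion toward the ester carbonyl; the product is achiral.

**Step 5**
Reactants: 7 3,6-dimethylcyclohepta-2,6-dien-1-one; 9 1-(propan-2-yl)cyclopropan-1-ol
Product: 13 (3R,3aR,8aS)-3-hydroxy-6,8a-dimethyl-3-(propan-2-yl)-2,3,3a,7,8,8a-hexahydroazulen-4(1H)-one (trans-fused), via zinc homoenolate 10 (not isolated), via zinc dienolate 11 (not isolated), via cis-fused zinc aldolate 12 (not isolated)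
Conditions: 9 (2.2 equiv), Et2Zn (1.1 equiv), THF, 0 °C → rt; then Cu(OTf)2 (5 mol%), L* (6 mol%), 7 (1.0 equiv), −30 °C → rt; then 40 °C, 8 h; then H2O
Reagents that add atoms: none
Why: Proposed new method: the zinc bis(cyclopropoxide) from 9 and Et2Zn ring-opens (β-carbon elimination, assisted by copper) to the β-zincio ketone 10, a homoenolate, which on the chiral NHC–copper centre adds 1,4 to one of the two homotopic β-carbons of 7 (ligand antipode chosen so that the quaternary carbon is 8aS), and the regiodefined zinc dienolate 11 closes the cyclopentane by intramolecular aldol addition onto the isopropyl ketone; closure on the planar enolate should first give the cis-fused aldolate 12, and warming lets the aldol reverse and re-close until the trans-fused zinc chelate predominates (trans being generally the more stable fusion for a bicyclo[5.3.0]decan-2-one, with C3–O and the C4 carbonyl bridged by zinc and isopropyl anti to the ring carbonyl, which fixes 3R and 3aR); the closest known reactions are zinc-homoenolate conjugate additions of cyclopropanols to enones, copper/NHC-catalysed asymmetric conjugate additions of organozinc reagents to 3-methylcyclohept-2-enone that build quaternary centres, and conjugate addition–aldol [3+2] annulations.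

**Step 6**
Reactants: 13 (3R,3aR,8aS)-3-hydroxy-6,8a-dimethyl-3-(propan-2-yl)-2,3,3a,7,8,8a-hexahydroazulen-4(1H)-one
Product: 14 (3R,3aS,4S,8aS)-6,8a-dimethyl-3-(propan-2-yl)-1,2,3,3a,4,7,8,8a-octahydroazulene-3,4-diol
Conditions: Me4NBH(OAc)3 (5 equiv), MeCN/AcOH (1:1), −30 → −20 °C; then aq. sodium potassium tartrate
Reagents that add atoms: none
Why: Evans–Saksena hydroxyl-directed reduction, in which the tertiary 3-OH exchanges onto boron and delivers hydride intramolecularly to the face of the C4 carbonyl on its own side, giving the anti-1,3-diol with the new carbinol 4S; the enone is reduced 1,2 only, because triacetoxyborohydride reacts solely through this internal delivery.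

**Step 7**
Reactants: 14 (3R,3aS,4S,8aS)-6,8a-dimethyl-3-(propan-2-yl)-1,2,3,3a,4,7,8,8a-octahydroazulene-3,4-diol; 15 4-methoxybenzoyl chloride
Product: 16 (3R,3aS,4S,8aS)-3-hydroxy-6,8a-dimethyl-3-(propan-2-yl)-1,2,3,3a,4,7,8,8a-octahydroazulen-4-yl 4-methoxybenzoate (target)
Conditions: Et3N (3 equiv), DMAP (0.2 equiv), CH2Cl2, 0 °C → rt
Reagents that add atoms: none
Why: DMAP-catalysed acylation (nucleophilic acyl substitution) takes place only at the secondary allylic hydroxyl, the tertiary hydroxyl next to isopropyl being inert under these conditions, and no stereocentre is touched.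

**Compound list**
1 | 2,5-dimethylfuran | Cc1ccc(C)o1 | starting material
2 | 1,1,3,3-tetrabromopropan-2-one | BrC(Br)C(=O)C(Br)Br | starting material
3 | 2,4-dibromo-1,5-dimethyl-8-oxabicyclo[3.2.1]oct-6-en-3-one (diastereomer mixture, not isolated) | CC12OC(C)(C=C1)C(Br)C(=O)C2Br | intermediate
4 | 1,5-dimethyl-8-oxabicyclo[3.2.1]oct-6-en-3-one (meso, configuration fixed by the bridge) | CC12CC(=O)CC(C)(O1)C=C2 | intermediate
5 | 1,5-dimethyl-8-oxabicyclo[3.2.1]octan-3-one (meso) | CC12CCC(C)(O1)CC(=O)C2 | intermediate
6 | 6-hydroxy-3,6-dimethylcyclohept-2-en-1-one (racemic, not isolated) | CC1=CC(=O)CC(C)(O)CC1 | intermediate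
7 | 3,6-dimethylcyclohepta-2,6-dien-1-one (achiral) | CC1=CC(=O)C=C(C)CC1 | intermediate
8 | methyl 2-methylpropanoate | COC(=O)C(C)C | starting material
9 | 1-(propan-2-yl)cyclopropan-1-ol | CC(C)C1(O)CC1 | intermediate
10 | bis(4-methyl-3-oxopentyl)zinc, the ring-opened form of zinc bis(1-isopropylcyclopropoxide) (not isolated) | CC(C)C(=O)CC[Zn]CCC(=O)C(C)C | intermediate
11 | (4-methyl-3-oxopentyl)zinc (S)-3,6-dimethyl-6-(4-methyl-3-oxopentyl)cyclohepta-1,3-dien-1-olate (not isolated) | CC(C)C(=O)CC[Zn]OC1=C[C@](C)(CCC(=O)C(C)C)CCC(C)=C1 | intermediate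
12 | cis-fused zinc aldolate, the (4-methyl-3-oxopentyl)zinc alkoxide of the (3S,3aS,8aS) hydroxy enone (not isolated) | O=C1C=C(C)CC[C@@]2(C)CC[C@](O[Zn]CCC(=O)C(C)C)(C(C)C)[C@@H]12 | intermediate
13 | (3R,3aR,8aS)-3-hydroxy-6,8a-dimethyl-3-(propan-2-yl)-2,3,3a,7,8,8a-hexahydroazulen-4(1H)-one | O=C1C=C(C)CC[C@@]2(C)CC[C@@](O)(C(C)C)[C@H]12 | intermediate
14 | (3R,3aS,4S,8aS)-6,8a-dimethyl-3-(propan-2-yl)-1,2,3,3a,4,7,8,8a-octahydroazulene-3,4-diol | O[C@H]1C=C(C)CC[C@@]2(C)CC[C@@](O)(C(C)C)[C@H]12 | intermediate
15 | 4-methoxybenzoyl chloride | COc1ccc(cc1)C(Cl)=O | starting material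
16 | (3R,3aS,4S,8aS)-3-hydroxy-6,8a-dimethyl-3-(propan-2-yl)-1,2,3,3a,4,7,8,8a-octahydroazulen-4-yl 4-methoxybenzoate | COc1ccc(C(=O)O[C@H]2C=C(C)CC[C@@]3(C)CC[C@@](O)(C(C)C)[C@H]23)cc1 | target

**Totals**
Total steps: 7. Longest linear sequence: 6 (steps 1, 2, 3, 5, 6, 7); step 4 is a one-step side branch.

**Steps most likely to fail**

Step 5 is the largest risk. A ketone homoenolate has not been added with enantiocontrol to a β,β-disubstituted dienone, the remaining enone of 13 could take a second addition, and the trans ring fusion rests on aldolate equilibration rather than on a kinetic preference, so the cis-fused (3S,3aS,8aS) isomer may have to be separated and recycled. The fallback separates the two bond formations and uses the homoenolate in masked, stoichiometric form. It sets out from 9: ring-opening bromination (NBS, CH2Cl2, 0 °C) gives 1-bromo-4-methylpentan-3-one F1, which is ketalised (ethylene glycol, TsOH cat., benzene, Dean–Stark) to 2-(2-bromoethyl)-2-(propan-2-yl)-1,3-dioxolane F2. Magnesium in THF converts this into {2-[2-(propan-2-yl)-1,3-dioxolan-2-yl]ethyl}magnesium bromide F3, which is added to dienone 7 under Cu(OTf)2/L* catalysis (L* as the enantiomer that leads to the S adduct; Et2O, −30 °C), a reagent class with direct precedent on 3-methylcyclohept-2-enones. This gives (S)-3,6-dimethyl-6-{2-[2-(propan-2-yl)-1,3-dioxolan-2-yl]ethyl}cyclohept-2-en-1-one F4. Mild acid (PPTS, acetone/H2O) unmasks (S)-3,6-dimethyl-6-(4-methyl-3-oxopentyl)cyclohept-2-en-1-one F5, and a reversible aldol cyclisation (KOtBu 0.1 equiv, tBuOH, rt) comes back to the route at 13.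

Step 3 is second. Acid may move a double bond out of cross-conjugation (to the 2,4-dienone), or the intermediate tertiary ketol may undergo retro-aldol ring opening. The fallback does the two eliminations separately under base. It sets out from 5: LiHMDS (1.1 equiv, THF, −78 → 0 °C) opens the oxygen bridge by E1cB and, after quench, the hydroxy enone 6 is isolated. Its tertiary alcohol is then eliminated through the mesylate (MsCl, Et3N, CH2Cl2, 0 °C; then DBU), again toward the carbonyl, which comes back to the route at 7. No new compound is made.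

Step 6 is third. The hindered tertiary hydroxyl may not engage the borohydride, so the reduction may stall or give the 4R alcohol. The fallback takes the opposite face on purpose and inverts. It sets out from 13: Luche reduction (NaBH4, CeCl3·7H2O, MeOH, −40 °C), with hydride entering opposite the angular methyl, gives (3R,3aS,4R,8aS)-6,8a-dimethyl-3-(propan-2-yl)-1,2,3,3a,4,7,8,8a-octahydroazulene-3,4-diol F6. Mitsunobu esterification with 4-methoxybenzoic acid (PPh3, DIAD, toluene, 0 °C → rt) inverts C4 and installs the ester in one operation, coming back to the route at 16 and bypassing 14.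

**Further compounds**
F1 | step 5 | 1-bromo-4-methylpentan-3-one | CC(C)C(=O)CCBr
F2 | step 5 | 2-(2-bromoethyl)-2-(propan-2-yl)-1,3-dioxolane | CC(C)C1(CCBr)OCCO1
F3 | step 5 | {2-[2-(propan-2-yl)-1,3-dioxolan-2-yl]ethyl}magnesium bromide | CC(C)C1(CC[Mg]Br)OCCO1
F4 | step 5 | (S)-3,6-dimethyl-6-{2-[2-(propan-2-yl)-1,3-dioxolan-2-yl]ethyl}cyclohept-2-en-1-one | CC1=CC(=O)C[C@](C)(CCC2(C(C)C)OCCO2)CC1
F5 | step 5 | (S)-3,6-dimethyl-6-(4-methyl-3-oxopentyl)cyclohept-2-en-1-one | CC1=CC(=O)C[C@](C)(CCC(=O)C(C)C)CC1
F0 | step 3 | none | none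
F6 | step 6 | (3R,3aS,4R,8aS)-6,8a-dimethyl-3-(propan-2-yl)-1,2,3,3a,4,7,8,8a-octahydroazulene-3,4-diol | O[C@@H]1C=C(C)CC[C@@]2(C)CC[C@@](O)(C(C)C)[C@H]12
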